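**Plan**

1. Retrosynthetic cuts: the C2 acetate goes back to a C2 ketone (reduction, then inversion) and the C3 methyl enol ether to α-oxidation beside that ketone, which is carried as a dimethyl ketal. The skeleton is then cut at C1–C7 (reverse α-ketol shift, C7 returns to C8), at C5–C6 and C7–C8 (retro-[2+2] to a 2-acyloxy enone and the (E)-propenylarene) and at C5–allyl (retro-Claisen).
2. Enabling feature: the cyclopentanone ring C8–C1–C7–C6–C5 is a cyclobutane C5–C6–C7–C8 widened by one bond. That cyclobutane lies on the C5–C8 edge of the six-membered ring C8–C1–C2–C3–C4–C5, whose C1 is then a ketone beside a C8 carbinol (an α-ketol).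
3. Forward order: the six-membered ring is bought (cyclohexane-1,2-dione) and receives the ketal, the enol oxygen and the allyl group; the four-membered ring is closed by enone–alkene photocycloaddition; it is enlarged to the five-membered ring of the bicyclo[3.2.1]octane by the ketol shift; C2 and C3 are then adjusted.
4. Stereochemistry: the photocycloaddition sets C5/C8 (cis fusion), C7 (aryl exo) and C6 (methyl endo, trans to aryl). The absolute sense comes from a (1S,4R)-camphanoyl enol ester whose diastereomeric adducts are separated. C1 follows from the suprafacial shift, C2 from exo-face hydride delivery and Mitsunobu inversion.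

Key step: step 7

Remark: carbons carry the target's bicyclo[3.2.1]octane locants in every intermediate (C1 OMe bridgehead, C2–C4 bridge, C5 allyl bridgehead, C6 methyl, C7 aryl, C8 carbonyl bridge). "Exo" means on the C8 side of the C6–C7 bridge and, in the cyclobutanes, on the convex face.
Remark: face selection is given to a covalently bound acyl auxiliary, not a chiral Lewis acid, because the tetrasubstituted enone has no α-hydrogen for two-point binding and a strong Lewis acid would endanger the ketal and the electron-rich alkene.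
Assumption: the camphanoyl group is taken to bias the two enone faces only modestly; the route relies on separating the two diastereomeric photoadducts, not on that bias.

Step 1
Reactants: 1 cyclohexane-1,2-dione
Product: 2 2,2-dimethoxycyclohexan-1-one
Conditions: HC(OMe)3, MeOH, TsOH·H2O (cat.), rt
Reagents that add atoms: trimethyl orthoformate, COC(OC)OC; methanol, CO
Why: Acid-catalysed ketalisation with the orthoformate as water scavenger should stop at the monoketal, because the first ketal inductively deactivates the neighbouring carbonyl towards a second ketalisation.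

Step 2
Reactants: 2 2,2-dimethoxycyclohexan-1-one
Product: 4 6-hydroxy-2,2-dimethoxycyclohexan-1-one (racemic), via potassium 6,6-dimethoxycyclohex-1-en-1-olate 3 (not isolated)
Conditions: KN(SiMe3)2, THF, −78 °C; then 2-(phenylsulfonyl)-3-phenyloxaziridine, −78 °C
Reagents that add atoms: 2-(phenylsulfonyl)-3-phenyloxaziridine, O=S(=O)(N1OC1c1ccccc1)c1ccccc1
Why: Enolate oxidation: the ketone can enolise only away from the ketal, and the potassium enolate is hydroxylated by the N-sulfonyloxaziridine; the new carbinol centre is formed racemic and is erased in step 3.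

Step 3
Reactants: 4 6-hydroxy-2,2-dimethoxycyclohexan-1-one
Product: 6 2-hydroxy-6,6-dimethoxycyclohex-2-en-1-one, via 3,3-dimethoxycyclohexane-1,2-dione 5 (not isolated)
Conditions: Dess–Martin periodinane, CH2Cl2, rt
Reagents that add atoms: none
Why: Dess–Martin oxidation of the acyloin gives the 1,2-diketone, which can enolise only on the side away from the ketal and should therefore be obtained as a single diosphenol.

Step 4
Reactants: 6 2-hydroxy-6,6-dimethoxycyclohex-2-en-1-one; 7 allyl bromide
Product: 8 2-(allyloxy)-6,6-dimethoxycyclohex-2-en-1-one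
Conditions: K2CO3, acetone, reflux
Reagents that add atoms: none
Why: Williamson ether synthesis: the acidic diosphenol is alkylated at oxygen by the allylic bromide under carbonate in acetone.

Step 5
Reactants: 8 2-(allyloxy)-6,6-dimethoxycyclohex-2-en-1-one
Product: 10 3-allyl-2-hydroxy-6,6-dimethoxycyclohex-2-en-1-one, via 6-allyl-3,3-dimethoxycyclohexane-1,2-dione 9 (not isolated)
Conditions: PhNEt2, 190 °C, sealed tube
Reagents that add atoms: none
Why: Claisen rearrangement of the allyl enol ether forms the C5–allyl bond at the former β-carbon, and the 1,2-diketone so formed enolises to the tetrasubstituted diosphenol, the basic solvent keeping the ketal from acid-induced loss of methanol.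

Step 6
Reactants: 10 3-allyl-2-hydroxy-6,6-dimethoxycyclohex-2-en-1-one; 11 (1S,4R)-camphanic chloride
Product: 12 2-allyl-5,5-dimethoxy-6-oxocyclohex-1-en-1-yl (1S,4R)-camphanate
Conditions: Et3N, DMAP (cat.), CH2Cl2, 0 °C → rt
Reagents that add atoms: none
Why: Acylation of the enolic hydroxyl under nucleophilic catalysis gives the 2-acyloxy enone chromophore and at the same time attaches a rigid acyl group of fixed configuration that has no α-hydrogen and cannot epimerise.

Step 7
Reactants: 12 2-allyl-5,5-dimethoxy-6-oxocyclohex-1-en-1-yl (1S,4R)-camphanate; 13 (E)-1,2-dimethoxy-4-(prop-1-enyl)benzene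
Product: 14 (1R,6S,7R,8S)-6-allyl-8-(3,4-dimethoxyphenyl)-3,3-dimethoxy-7-methyl-2-oxobicyclo[4.2.0]octan-1-yl (1S,4R)-camphanate (cis-fused; aryl exo; methyl endo)
Conditions: hν (365 nm LED, Pyrex), 13 (5 equiv), NaHCO3 (solid), degassed CH2Cl2, −40 °C; diastereomers separated on SiO2, then crystallisation
Reagents that add atoms: none
Why: Proposed new method: light absorbed only by the enone (n→π*; the alkene is transparent at 365 nm) gives, after intersystem crossing, the triplet enone, whose β-carbon C5 bonds to the methyl-bearing alkene carbon C6 to leave a 1,4-biradical stabilised at both ends (C7 benzylic, C8 captodative between the acyloxy oxygen and the C1 carbonyl); spin inversion and C7–C8 coupling then close the cyclobutane, the one ring formed, by radical–radical recombination (formal [2+2]), while less stabilised biradicals that bond through C8 first are expected to revert. The closest known reactions are intermolecular [2+2] photocycloadditions of 2-acyloxycycloalk-2-enones with simple alkenes and of cyclic enones with arylalkenes; a tetrasubstituted 2-acyloxy enone has not been joined head-to-head to a 1,2-disubstituted styrene. C5 and C8 should come out cis because the relaxed enoxy radical at C8 can close a four-membered ring on the six-membered ring without strain only on the face that already carries C6; C7 should turn its aryl group to the convex face, next to the small ester oxygen and away from the ketal-bearing ring, and C6 should keep methyl trans to aryl (endo), since the stepwise closure gives this arrangement even if the alkene is E/Z-scrambled by energy transfer. Which enone face reacts is biased only by the rigid camphanoyl group standing perpendicular to the enone plane on the reacting α-carbon; it makes the two cis-fused exo-aryl adducts diastereomers, and the (1R,6S,7R,8S) one is to be isolated by chromatography and crystallisation. The step therefore needs head-to-head regiochemistry (secured by the captodative acyloxy ketone and the aryl group), cis fusion with exo aryl (ring strain and convex-face closure) and one enone face (auxiliary plus separation).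

Step 8
Reactants: 14 (1R,6S,7R,8S)-6-allyl-8-(3,4-dimethoxyphenyl)-3,3-dimethoxy-7-methyl-2-oxobicyclo[4.2.0]octan-1-yl (1S,4R)-camphanate
Product: 16 (1R,5S,6R,7S)-5-allyl-7-(3,4-dimethoxyphenyl)-1-hydroxy-2,2-dimethoxy-6-methylbicyclo[3.2.1]octan-8-one, via cyclobutanol α-ketol 15 (not isolated)
Conditions: K2CO3, MeOH, 0 °C → rt
Reagents that add atoms: none
Why: Methanolysis of the α-keto tertiary ester frees the cyclobutanol, and its alkoxide undergoes the strain-driven α-ketol (acyloin) rearrangement in which the exocyclic C8–C7 bond, the one that can stand parallel to the C1 carbonyl π-orbital in the cis-fused ring, migrates suprafacially with retention at C7, so that C1 is created with C7 on the face that carried the cyclobutane and C8 becomes the bridging ketone.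

Step 9
Reactants: 16 (1R,5S,6R,7S)-5-allyl-7-(3,4-dimethoxyphenyl)-1-hydroxy-2,2-dimethoxy-6-methylbicyclo[3.2.1]octan-8-one
Product: 17 (1R,5S,6R,7S)-5-allyl-7-(3,4-dimethoxyphenyl)-1,2,2-trimethoxy-6-methylbicyclo[3.2.1]octan-8-one
Conditions: MeOTf, 2,6-di-tert-butyl-4-methylpyridine, CH2Cl2, rt
Reagents that add atoms: methyl trifluoromethanesulfonate, COS(=O)(=O)C(F)(F)F
Why: O-Methylation of the hindered tertiary α-hydroxy ketone with a strong neutral methylating agent and a non-nucleophilic base avoids the free alkoxide and with it any reverse or second ketol shift.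

Step 10
Reactants: 17 (1R,5S,6R,7S)-5-allyl-7-(3,4-dimethoxyphenyl)-1,2,2-trimethoxy-6-methylbicyclo[3.2.1]octan-8-one
Product: 18 (1S,5S,6R,7S)-5-allyl-7-(3,4-dimethoxyphenyl)-1-methoxy-6-methylbicyclo[3.2.1]octane-2,8-dione
Conditions: 2 M aq HCl, THF, 40 °C
Reagents that add atoms: water, O
Why: Acid hydrolysis of the dimethyl ketal, now no longer α to a carbonyl group, releases the C2 ketone, while the tertiary methyl ether, the aryl ethers and the non-enolisable C8 ketone are stable to aqueous acid.

Step 11
Reactants: 18 (1S,5S,6R,7S)-5-allyl-7-(3,4-dimethoxyphenyl)-1-methoxy-6-methylbicyclo[3.2.1]octane-2,8-dione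
Product: 20 (1R,5R,6R,7S)-5-allyl-7-(3,4-dimethoxyphenyl)-3-hydroxy-1-methoxy-6-methylbicyclo[3.2.1]octane-2,8-dione (C3 epimers), via potassium C2 enolate 19 (not isolated)
Conditions: KN(SiMe3)2, THF, −78 °C; then 2-(phenylsulfonyl)-3-phenyloxaziridine, −78 °C
Reagents that add atoms: 2-(phenylsulfonyl)-3-phenyloxaziridine, O=S(=O)(N1OC1c1ccccc1)c1ccccc1
Why: Enolate oxidation: C2 can enolise only towards C3 (C1 is quaternary and C8 has no α-hydrogen), so the potassium enolate is hydroxylated at C3 alone, and the configuration of this carbinol is irrelevant because step 12 removes it.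

Step 12
Reactants: 20 (1R,5R,6R,7S)-5-allyl-7-(3,4-dimethoxyphenyl)-3-hydroxy-1-methoxy-6-methylbicyclo[3.2.1]octane-2,8-dione
Product: 22 (1R,5S,6R,7S)-5-allyl-7-(3,4-dimethoxyphenyl)-3-hydroxy-1-methoxy-6-methylbicyclo[3.2.1]oct-3-ene-2,8-dione, via bicyclic 2,3,8-trione 21 (not isolated)
Conditions: Dess–Martin periodinane, CH2Cl2, rt
Reagents that add atoms: none
Why: Dess–Martin oxidation gives the 2,3-diketone, which can enolise only towards C4 and should therefore settle as the diosphenol with the C3=C4 double bond of the target.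

Step 13
Reactants: 22 (1R,5S,6R,7S)-5-allyl-7-(3,4-dimethoxyphenyl)-3-hydroxy-1-methoxy-6-methylbicyclo[3.2.1]oct-3-ene-2,8-dione
Product: 23 (1R,5S,6R,7S)-5-allyl-7-(3,4-dimethoxyphenyl)-1,3-dimethoxy-6-methylbicyclo[3.2.1]oct-3-ene-2,8-dione
Conditions: Me2SO4, K2CO3, acetone, rt
Reagents that add atoms: dimethyl sulfate, COS(=O)(=O)OC
Why: O-Alkylation of the diosphenolate with a hard methylating agent fixes the C3 methyl enol ether, C-methylation at C4 being disfavoured beside the quaternary C5.

Step 14
Reactants: 23 (1R,5S,6R,7S)-5-allyl-7-(3,4-dimethoxyphenyl)-1,3-dimethoxy-6-methylbicyclo[3.2.1]oct-3-ene-2,8-dione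
Product: 24 (1S,2R,5S,6R,7S)-5-allyl-7-(3,4-dimethoxyphenyl)-2-hydroxy-1,3-dimethoxy-6-methylbicyclo[3.2.1]oct-3-en-8-one (hydroxyl equatorial; anti to C8)
Conditions: NaBH4, CeCl3·7H2O, MeOH, −78 °C
Reagents that add atoms: none
Why: Luche reduction: the CeCl3-activated conjugated C2 carbonyl should be reduced 1,2 in preference to the bridging C8 ketone, which is flanked by two quaternary carbons and masked as its hemiketal in methanol, and hydride should arrive from the open exo face because the endo face is screened by the C6–C7 bridge with its endo hydrogen and methyl, which sets C2 with the hydroxyl anti to C8.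

Step 15
Reactants: 24 (1S,2R,5S,6R,7S)-5-allyl-7-(3,4-dimethoxyphenyl)-2-hydroxy-1,3-dimethoxy-6-methylbicyclo[3.2.1]oct-3-en-8-one
Product: 25 (1S,2S,5S,6R,7S)-5-allyl-7-(3,4-dimethoxyphenyl)-1,3-dimethoxy-6-methyl-8-oxobicyclo[3.2.1]oct-3-en-2-yl acetate
Conditions: PPh3, DIAD, AcOH, toluene, 0 °C → rt
Reagents that add atoms: acetic acid, CC(=O)O
Why: Mitsunobu reaction: the oxyphosphonium derivative of the allylic alcohol is displaced by acetate in an SN2 step from the unhindered exo face, which inverts C2 to the axial acetate of the target, elimination being impossible because C1 is quaternary and C3 is vinylic.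

**Compound list**

1 | cyclohexane-1,2-dione | O=C1CCCCC1=O | starting material
2 | 2,2-dimethoxycyclohexan-1-one | COC1(OC)CCCCC1=O | intermediate
3 | potassium 6,6-dimethoxycyclohex-1-en-1-olate (not isolated) | COC1(OC)CCCC=C1[O-].[K+] | intermediate
4 | 6-hydroxy-2,2-dimethoxycyclohexan-1-one (racemic) | COC1(OC)CCCC(O)C1=O | intermediate
5 | 3,3-dimethoxycyclohexane-1,2-dione (not isolated) | COC1(OC)CCCC(=O)C1=O | intermediate
6 | 2-hydroxy-6,6-dimethoxycyclohex-2-en-1-one | COC1(OC)CCC=C(O)C1=O | intermediate
7 | allyl bromide (3-bromoprop-1-ene) | C=CCBr | starting material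
8 | 2-(allyloxy)-6,6-dimethoxycyclohex-2-en-1-one | C=CCOC1=CCCC(OC)(OC)C1=O | intermediate
9 | 6-allyl-3,3-dimethoxycyclohexane-1,2-dione (racemic, not isolated) | C=CCC1CCC(OC)(OC)C(=O)C1=O | intermediate
10 | 3-allyl-2-hydroxy-6,6-dimethoxycyclohex-2-en-1-one | C=CCC1=C(O)C(=O)C(OC)(OC)CC1 | intermediate
11 | (1S,4R)-camphanic chloride, (1S,4R)-4,7,7-trimethyl-3-oxo-2-oxabicyclo[2.2.1]heptane-1-carbonyl chloride | ClC(=O)[C@@]12CC[C@@](C)(C(=O)O1)C2(C)C | starting material
12 | 2-allyl-5,5-dimethoxy-6-oxocyclohex-1-en-1-yl (1S,4R)-4,7,7-trimethyl-3-oxo-2-oxabicyclo[2.2.1]heptane-1-carboxylate (camphanate) | C=CCC1=C(OC(=O)[C@@]23CC[C@@](C)(C(=O)O2)C3(C)C)C(=O)C(OC)(OC)CC1 | intermediate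
13 | (E)-1,2-dimethoxy-4-(prop-1-enyl)benzene | C/C=C/c1ccc(OC)c(OC)c1 | starting material
14 | (1R,6S,7R,8S)-6-allyl-8-(3,4-dimethoxyphenyl)-3,3-dimethoxy-7-methyl-2-oxobicyclo[4.2.0]octan-1-yl (1S,4R)-camphanate; cis-fused, aryl exo, methyl endo | C=CC[C@]12CCC(OC)(OC)C(=O)[C@@]1(OC(=O)[C@@]34CC[C@@](C)(C(=O)O3)C4(C)C)[C@H](c1ccc(OC)c(OC)c1)[C@H]2C | intermediate
15 | (1R,6S,7R,8S)-6-allyl-8-(3,4-dimethoxyphenyl)-1-hydroxy-3,3-dimethoxy-7-methylbicyclo[4.2.0]octan-2-one (not isolated) | C=CC[C@]12CCC(OC)(OC)C(=O)[C@@]1(O)[C@H](c1ccc(OC)c(OC)c1)[C@H]2C | intermediate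
16 | (1R,5S,6R,7S)-5-allyl-7-(3,4-dimethoxyphenyl)-1-hydroxy-2,2-dimethoxy-6-methylbicyclo[3.2.1]octan-8-one; aryl exo, methyl endo | C=CC[C@]12CCC(OC)(OC)[C@](O)(C1=O)[C@H](c1ccc(OC)c(OC)c1)[C@H]2C | intermediate
17 | (1R,5S,6R,7S)-5-allyl-7-(3,4-dimethoxyphenyl)-1,2,2-trimethoxy-6-methylbicyclo[3.2.1]octan-8-one | C=CC[C@]12CCC(OC)(OC)[C@](OC)(C1=O)[C@H](c1ccc(OC)c(OC)c1)[C@H]2C | intermediate
18 | (1S,5S,6R,7S)-5-allyl-7-(3,4-dimethoxyphenyl)-1-methoxy-6-methylbicyclo[3.2.1]octane-2,8-dione | C=CC[C@]12CCC(=O)[C@](OC)(C1=O)[C@H](c1ccc(OC)c(OC)c1)[C@H]2C | intermediate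
19 | potassium enolate of 18 (C2–O−, C2=C3; not isolated) | C=CC[C@]12CC=C([O-])[C@](OC)(C1=O)[C@H](c1ccc(OC)c(OC)c1)[C@H]2C.[K+] | intermediate
20 | (1R,5R,6R,7S)-5-allyl-7-(3,4-dimethoxyphenyl)-3-hydroxy-1-methoxy-6-methylbicyclo[3.2.1]octane-2,8-dione (C3 not controlled) | C=CC[C@]12CC(O)C(=O)[C@](OC)(C1=O)[C@H](c1ccc(OC)c(OC)c1)[C@H]2C | intermediate
21 | (1R,5R,6R,7S)-5-allyl-7-(3,4-dimethoxyphenyl)-1-methoxy-6-methylbicyclo[3.2.1]octane-2,3,8-trione (not isolated) | C=CC[C@]12CC(=O)C(=O)[C@](OC)(C1=O)[C@H](c1ccc(OC)c(OC)c1)[C@H]2C | intermediate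
22 | (1R,5S,6R,7S)-5-allyl-7-(3,4-dimethoxyphenyl)-3-hydroxy-1-methoxy-6-methylbicyclo[3.2.1]oct-3-ene-2,8-dione | C=CC[C@]12C=C(O)C(=O)[C@](OC)(C1=O)[C@H](c1ccc(OC)c(OC)c1)[C@H]2C | intermediate
23 | (1R,5S,6R,7S)-5-allyl-7-(3,4-dimethoxyphenyl)-1,3-dimethoxy-6-methylbicyclo[3.2.1]oct-3-ene-2,8-dione | C=CC[C@]12C=C(OC)C(=O)[C@](OC)(C1=O)[C@H](c1ccc(OC)c(OC)c1)[C@H]2C | intermediate
24 | (1S,2R,5S,6R,7S)-5-allyl-7-(3,4-dimethoxyphenyl)-2-hydroxy-1,3-dimethoxy-6-methylbicyclo[3.2.1]oct-3-en-8-one; hydroxyl anti to C8 | C=CC[C@]12C=C(OC)[C@@H](O)[C@](OC)(C1=O)[C@H](c1ccc(OC)c(OC)c1)[C@H]2C | intermediate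
25 | (1S,2S,5S,6R,7S)-5-allyl-7-(3,4-dimethoxyphenyl)-1,3-dimethoxy-6-methyl-8-oxobicyclo[3.2.1]oct-3-en-2-yl acetate | C=CC[C@]12C=C(OC)[C@H](OC(C)=O)[C@](OC)(C1=O)[C@H](c1ccc(OC)c(OC)c1)[C@H]2C | target

**Count and risks**

Total steps: 15. Longest linear sequence: 15 steps (1 → 25); 7, 11 and 13 are purchased and enter in steps 4, 6 and 7.

Step 7 (proposed new method). The triplet enone may bond first through C8 and give head-to-tail cyclobutanes. The biradical may close to trans-fused or endo-aryl isomers. Energy transfer to the propenylarene may use up the excitation without bond formation. The two enone faces may be discriminated too weakly for a practical separation.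

Step 8. Under the equilibrating alkoxide conditions the ring-fusion bond C8–C5 may migrate in place of C8–C7 (ring contraction to a bicyclo[3.3.0]octane ketol). The product alkoxide may undergo a second 1,2-shift of C2, or the hindered tertiary ester may be cleaved too slowly. The fallback takes the shift out of the alkoxide manifold and separates it from the deacylation. From 14 the camphanoyl group is removed by ammonolysis (NH3, MeOH, 0 °C), which should stop at the neutral cyclobutanol ketol 15. Isolated 15 is then rearranged with Al(OtBu)3 in toluene at 60 °C. There a five-membered aluminium chelate of the C8 oxygen and the C1 carbonyl holds the exocyclic C8–C7 bond over the carbonyl, and the migrating benzylic carbon can carry positive charge. The product is 16, where the route is rejoined (F0: no compound outside the compound list).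

Step 15. The oxyphosphonium ion at the neopentyl-type allylic carbon may form slowly, or acetate may attack C4 with allylic transposition instead of C2. The fallback splits activation and displacement into two operations with a small leaving group. From 24 the (1S,2R,5S,6R,7S)-5-allyl-7-(3,4-dimethoxyphenyl)-1,3-dimethoxy-6-methyl-8-oxobicyclo[3.2.1]oct-3-en-2-yl methanesulfonate F1 is made (MsCl, Et3N, CH2Cl2, −20 °C) and used crude. It is displaced with CsOAc and 18-crown-6 in toluene at rt, an SN2 inversion by a naked acetate that needs no bulky phosphonium group. The product is 25.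

**Further compounds**

F0 | step 8 | none | none
F1 | step 15 | (1S,2R,5S,6R,7S)-5-allyl-7-(3,4-dimethoxyphenyl)-1,3-dimethoxy-6-methyl-8-oxobicyclo[3.2.1]oct-3-en-2-yl methanesulfonate | C=CC[C@]12C=C(OC)[C@@H](OS(C)(=O)=O)[C@](OC)(C1=O)[C@H](c1ccc(OC)c(OC)c1)[C@H]2C
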